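The numbers are invented.

Every target formed in this flask brought a weak acid with it, and that weak acid then took substrate away to side product.

    substrate + weak acid → side product (k1 = 0.0056 /M/s)
    substrate + acid → weak acid + acid + target (k2 = 0.025 /M/s)
    substrate → weak acid + target (k3 = 1.1 × 10⁻⁵ /s)
    weak acid ⇌ conjugate base + acid, settled at all times (K4 = 7.9 × 10⁻¹⁰ M)

substrate 0.050 M; acid 1.50 mM; time 15 h

- part of the substrate that has reacted at 15 h
- pH of the solution at 15 h

How fast did the two routes to target run? With the acid at its charge they were pseudo-first-order in substrate, with a joint rate constant of 0.175 /h.

At what weak acid did the side reaction catch up? I divided that constant by the side reaction's rate constant and got 0.00866 M. This crossing level is the weak acid at which the side reaction uses substrate as fast as the two routes to target together. The side reaction also uses up weak acid, so in my reckoning weak acid stopped climbing at the same level. There the conjugate base is 4.56 × 10⁻⁹ M, far less than the 1.50 mM of acid charged, so I kept the pH of the charge.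

Was the level reached in time? Weak acid had a half-life of 0.69 h by the side reaction at the charged substrate, short against 15 h, so I took the flask to sit near the level for most of the run. I then reckoned substrate to fall at twice the joint rate, halving every 1.98 h. My estimate left 0.531 % of the substrate, so 99.5 % reacted.

The forecast gave 99.7 % reacted and pH 2.82, with the acid that “acts purely as a catalyst”.

The flask gave 99.3 % reacted and pH 2.82. Its weak acid stood at 0.00836 M at 15.0 h, below the level, and at 2.14 h the acid route was using substrate at 0.95 of the rate of the side reaction. In the neighbour flask with 0.0060 M of acid the level is 0.0288 M. That flask's substrate stood at 0 % at 15.0 h with weak acid at 0.0203 M, under its level, and its target came to 70.3 % of the substrate charged, against 58.0 % in the first flask.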